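One mole of G marks one exchange, so the rate of G is the rate of the whole chain.

- gamma: J 0.25 M; Q 1.50 equiv; time 5.0 h
- alpha: J 0.25 M; Q 4.50 equiv; time 5.0 h

    J + Q → G + D (k1 = 0.0312 /M/min)
    J + L ⇌ J.L, settled at all times (K2 = 50 /M)
    Z + Q → G + L (k3 = 0.0134 /M/min)
    E + Q → G + Z (k4 = 0.0115 /M/min)
    D + Q → G + E (k5 = 0.0185 /M/min)

- which of these there is most of at the end, counted by the J in it, gamma (J / D / Z / L / E)
- which of these there is most of at the end, counted by the J in it, alpha (J / D / Z / L / E)
- final amount of the leader among these, as a percentage of the J charged, in gamma
- final amount of the leader among these, as a percentage of the J charged, in alpha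

- percentages count the J that a species holds: one J.L counts as two
- L is meant together with its J.L
- in an amount of L, one J.L counts as one L
- run time (gamma): 5.0 h

At the start of gamma, G forms at 0.175 M/h, and two things slow it. First, J gives way to D, whose step is slower than that of J by a factor 0.593. That constant lies between the first and the others, so my reckoning takes it as the mean constant of the chain and sets J.L aside. Second, Q falls, with a time constant τ, the inverse of that mean constant times the charge of J. Here τ is 3.60 h, shorter than the run, and gamma and alpha share it. Averaged over the run, the slowing factor S is 0.541, so you count 2.70 h of full-rate time.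

At a given Q, each step is pseudo-first-order in its complex. The exposure n, the first step's constant times the charged Q times that counted time, then places each flask on the chain, and any later step receives n scaled by its constant. Exposure gives this share of the J charged:

| Flask | n | J | D | E | Z | L |
|---|---|---|---|---|---|---|
| gamma | 1.90 | 15.0% | 42.9% | 31.8% | 8.18% | 2.11% |
| alpha | 5.69 | 0.337% | 7.57% | 29.9% | 26.6% | 35.6% |

So I commit to D at 42.9% in gamma, and L at 35.6% in alpha.

The forecast names the same leaders but gives other amounts: D at 46% in gamma, where “the chain stalls early and the singly exchanged D leads”, and L at 37% in alpha.

The simulation gives D at 45.4% in gamma and L at 37.5% in alpha. J.L holds 1.71% in gamma and 4.20% in alpha. Alpha's exposure is 2.99 times gamma's, and the difference in equivalents of Q is the main reason for the gap in L: with gamma's equivalents, alpha's 37.5% of L falls to 1.20%.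

In a neighbour flask with alpha's equivalents on 0.10 M of J, τ lengthens and n is 3.23, between gamma's and alpha's. That puts E at 40.8%, more than D at 26.4%. The computed neighbour flask holds most of its J in E, at 40.2%.

Its constants were set for the occasion; what happens was integrated by code.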